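**Retrosynthetic overview**

1. Target 30 ⇐ acetylation of β-hydroxy ketone 29 ⇐ C1 epimerisation (kinetic protonation) of 27 ⇐ N–O cleavage of 2-isoxazoline 26, a masked aldol.
2. 26 ⇐ intramolecular nitrile oxide–alkene cycloaddition of oxime 24, which closes the cyclopentane and the isoxazoline together on a fully substituted cyclohexane.
3. Cyclohexane 22 ⇐ bis-epoxide 15, by pyran opening, Takai olefination, oxidation to the glycidate and epoxide-to-exocyclic-allylic-alcohol isomerisation.
4. 15 ⇐ Diels–Alder adduct 13 of dienyl ester 12 and (S)-acetoxypyranone 3, which sets the all-cis ring array; 3 ⇐ furfuryl alcohol.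
5. Ring order: pyranone → cyclohexene → two oxiranes → (pyran opened) → cyclopentane + isoxazoline → (isoxazoline opened).

Assumption: the stereochemistry is taken exactly as encoded in the SMILES (C1 side chain cis to C7, (R)-2-methylbutanoate); ring positions of intermediates follow the numbering used in their names.

**Route**

Step 1
Reactants: 1 furan-2-ylmethanol
Product: 2 rac-6-hydroxy-2H-pyran-3(6H)-one
Conditions: mCPBA, CH2Cl2, 0 °C
Reagents that add atoms: mCPBA (3-chloroperoxybenzoic acid), O=C(OO)c1cccc(Cl)c1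
Why: Achmatowicz oxidative ring expansion, in which peracid oxidation of the furan gives a (Z)-ene-dione that closes to the pyranone hemiacetal, whose single stereocentre stays labile.

Step 2
Reactants: 2 rac-6-hydroxy-2H-pyran-3(6H)-one
Product: 3 (S)-6-acetoxy-2H-pyran-3(6H)-one
Conditions: Ac2O, iPr2NEt, benzotetramisole (5 mol %, enantiomer that gives the S acetate), CHCl3, 0 °C
Reagents that add atoms: acetic anhydride, CC(=O)OC(C)=O
Why: Dynamic kinetic resolution by enantioselective acyl transfer, in which the lactol epimerises through its open form while the chiral isothiourea acylates only one hemiacetal enantiomer, so C6 is set by the catalyst.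

Step 3
Reactants: 4 methyl 3,3-dimethoxypropanoate; 5 2-(triphenylphosphoranylidene)propanal
Product: 7 (E)-5,5-dimethoxy-2-methylpent-2-enal, via 3,3-dimethoxypropanal 6 (not isolated)
Conditions: iBu2AlH, CH2Cl2, −78 °C; then 5, −78 °C to rt
Reagents that add atoms: none
Why: Half-reduction of the ester through the aluminium hemiacetal and in-situ Wittig olefination with the stabilised ylide, which gives the E trisubstituted enal; no stereocentre is formed.

Step 4
Reactants: 7 (E)-5,5-dimethoxy-2-methylpent-2-enal; 8 2-(dichloromethyl)-4,4,5,5-tetramethyl-1,3,2-dioxaborolane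
Product: 10 potassium [(1E,3E)-6,6-dimethoxy-3-methylhexa-1,3-dien-1-yl]trifluoroborate, via dienyl pinacol boronate 9 (not isolated)
Conditions: CrCl2, LiI, THF, rt; then KHF2, MeOH/H2O
Reagents that add atoms: potassium hydrogen difluoride (KHF2), F.[F-].[K+]
Why: Takai–Utimoto boryl-olefination, in which the gem-dichromium carbenoid from 8 adds to the aldehyde and eliminates to the E alkenylboronate, which KHF2 converts into the bench-stable trifluoroborate.

Step 5
Reactants: 10 potassium dienyltrifluoroborate; 11 (E)-3-methylpent-2-enoic acid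
Product: 12 (1E,3E)-6,6-dimethoxy-3-methylhexa-1,3-dien-1-yl (E)-3-methylpent-2-enoate
Conditions: CuBr (10 mol %), DMAP, 4 Å MS, O2 (1 atm), CH2Cl2, 40 °C
Reagents that add atoms: none
Why: Chan–Lam-type copper-catalysed oxidative C–O coupling of an alkenyltrifluoroborate with a carboxylic acid, which keeps the alkene geometry and gives the (1E,3E)-dienyl ester.

Step 6
Reactants: 12 dienyl ester; 3 (S)-6-acetoxy-2H-pyran-3(6H)-one
Product: 13 (1S)-1-acetoxy-8-(2,2-dimethoxyethyl)-7-methyl-4-oxo-3,4,4a,5,8,8a-hexahydro-1H-isochromen-5-yl (E)-3-methylpent-2-enoate (cis-fused; H-4a, H-5, H-8, H-8a all cis)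
Conditions: toluene, BHT (cat.), 110 °C, sealed tube
Reagents that add atoms: none
Why: Normal-demand Diels–Alder reaction in which the acyloxy and 3-methyl groups of the diene direct the enone α-carbon to the acyloxy terminus and the cyclic enone reacts endo on the face anti to its 6-acetoxy group, so four contiguous all-cis ring stereocentres are set in the absolute sense dictated by 3.

Step 7
Reactants: 13 Diels–Alder adduct
Product: 14 4-methylidene analogue of 13
Conditions: Zn, CH2Br2, TiCl4, THF/CH2Cl2, 0 °C to rt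
Reagents that add atoms: dibromomethane, BrCBr
Why: Takai–Lombardo methylenation with the non-basic zinc–titanium methylene reagent converts the ketone into the exocyclic alkene without epimerising the adjacent ring-fusion carbon or touching the esters.

Step 8
Reactants: 14 methylidene pyran
Product: 15 bis-epoxide of 14 (6,7-epoxide oxygen cis to H-5 and H-8; spiro-oxirane oxygen cis to H-4a)
Conditions: mCPBA (2.5 equiv), CH2Cl2, 0 °C to rt
Reagents that add atoms: mCPBA (3-chloroperoxybenzoic acid), O=C(OO)c1cccc(Cl)c1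
Why: Prilezhaev epoxidation of the two electron-rich alkenes (the enoate is inert), the ring alkene being attacked anti to the allylic ester and the other cis substituents and the exocyclic alkene on the convex face of the cis-fused pyran, which sets the future C5 oxygen and the quaternary oxirane carbon.

Step 9
Reactants: 15 bis-epoxide
Product: 16 lactol (1-hydroxy analogue of 15, anomer mixture)
Conditions: N2H4·AcOH, DMF, rt
Reagents that add atoms: none
Why: Chemoselective hydrazinolysis of the acetal (anomeric) acetate, far more electrophilic than the hindered conjugated ester, frees the lactol without touching any stereocentre.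

Step 10
Reactants: 16 lactol
Product: 17 2-(2,2-dimethoxyethyl)-4-[2-(hydroxymethyl)oxiran-2-yl]-1-methyl-3-[(E)-prop-1-enyl]-7-oxabicyclo[4.1.0]heptan-5-yl (E)-3-methylpent-2-enoate
Conditions: CrCl2, CH3CHI2, THF, 0 °C to rt
Reagents that add atoms: 1,1-diiodoethane, CC(I)I
Why: Takai alkylidenation, in which the gem-dichromium reagent from CH3CHI2 olefinates the open hydroxy-aldehyde form of the lactol E-selectively under non-basic conditions, so the α-stereocentre is kept and the primary alcohol is released.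

Step 11
Reactants: 17 epoxy alcohol
Product: 19 methyl glycidate (methyl ester of 18; oxirane carbon S), via epoxy acid 18 (not isolated)
Conditions: TEMPO (cat.), NaOCl (cat.), NaClO2, pH 6.7 phosphate buffer, MeCN, 35 °C; then TMSCHN2, toluene/MeOH, 0 °C
Reagents that add atoms: sodium chlorite (NaClO2), [Na+].[O-]Cl=O; trimethylsilyldiazomethane, C[Si](C)(C)C=[N+]=[N-]
Why: TEMPO/chlorite oxidation of the primary 2,3-epoxy alcohol to the glycidic acid at buffered pH, where acetal, alkene and epoxides survive, followed by immediate diazoalkane methylation; no stereocentre is touched.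

Step 12
Reactants: 19 methyl glycidate
Product: 20 methyl (2S)-2-[5-(2,2-dimethoxyethyl)-3-hydroxy-4-methylidene-2-{[(E)-3-methylpent-2-enoyl]oxy}-6-[(E)-prop-1-enyl]cyclohexyl]oxirane-2-carboxylate
Conditions: Et2Al(NC9H18) (diethylaluminium 2,2,6,6-tetramethylpiperidide), toluene, 0 °C
Reagents that add atoms: none
Why: Yamamoto aluminium-amide isomerisation of a trisubstituted epoxide to the allylic alcohol, in which syn β-elimination removes the least hindered (methyl) hydrogen to give the exocyclic alkene with the C–O configuration retained, while the glycidate, whose only β-hydrogen is a hindered ring methine, is left alone.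

Step 13
Reactants: 20 allylic alcohol; 21 (R)-2-methylbutanoic acid
Product: 22 (2R)-2-methylbutanoate of 20 at the 3-hydroxyl
Conditions: DCC, DMAP (cat.), CH2Cl2, 0 °C
Reagents that add atoms: none
Why: Steglich esterification of the allylic alcohol, run cold with catalytic DMAP so that the α-stereocentre of the acid stays intact; no new stereocentre is formed.

Step 14
Reactants: 22 diester acetal
Product: 24 aldoxime of 23 (E/Z mixture), via aldehyde 23 (not isolated)
Conditions: PPTS, acetone/H2O, 45 °C; then NH2OH·HCl, NaOAc, MeOH, rt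
Reagents that add atoms: hydroxylamine hydrochloride, NO.Cl
Why: Acid-catalysed acetal hydrolysis followed by oxime condensation of the freed aldehyde; no stereocentre is involved.

Step 15
Reactants: 24 aldoxime
Product: 26 tricyclic 2-isoxazoline (cis-hydrindane with C2=N–O–CH(CH3) fused across C1–C2; H-1 trans to H-7a), via nitrile oxide 25 (not isolated)
Conditions: PhI(OAc)2, MeOH, 0 °C to rt
Reagents that add atoms: none
Why: Intramolecular nitrile oxide–alkene 1,3-dipolar cycloaddition, in which the 5-exo mode closes the cis-fused cyclopentane and the 2-isoxazoline in one event; suprafacial addition to the E alkene, reacting in its allylic-strain-minimised rotamer with the dipole on the convex face, fixes the S carbinol carbon while C1 emerges epimeric to the target.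

Step 16
Reactants: 26 isoxazoline
Product: 27 β-hydroxy ketone, C1 epimer of 29
Conditions: Mo(CO)6, MeCN/H2O, 80 °C
Reagents that add atoms: water, O
Why: Reductive N–O cleavage of the 2-isoxazoline by Mo(CO)6 and hydrolysis of the β-hydroxy imine unmask the aldol without affecting the alkenes, esters or stereocentres.

Step 17
Reactants: 27 β-hydroxy ketone (C1 epimer)
Product: 29 desacetyl target, via bis-silyl enol ether 28 (not isolated)
Conditions: TMSOTf, Et3N, CH2Cl2, 0 °C to rt; then HF·pyridine, THF, −78 °C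
Reagents that add atoms: none
Why: Regioselective formation of the more substituted (thermodynamic) silyl enol ether followed by kinetic C-protonation from the convex face of the cis-hydrindane inverts C1 and places the side chain on the concave face cis to C7, while any enol ether formed toward C3 simply returns 27.

Step 18
Reactants: 29 desacetyl target
Product: 30 CNP0251769.2
Conditions: Ac2O, pyridine, 0 °C
Reagents that add atoms: acetic anhydride, CC(=O)OC(C)=O
Why: Acyl-transfer acetylation of the secondary alcohol, run cold to avoid β-elimination or C1 epimerisation, gives the target.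

**Compound list**

1 | furan-2-ylmethanol (furfuryl alcohol) | OCc1ccco1 | starting material
2 | rac-6-hydroxy-2H-pyran-3(6H)-one | O=C1COC(O)C=C1 | intermediate
3 | (S)-6-acetoxy-2H-pyran-3(6H)-one | O=C1CO[C@@H](OC(C)=O)C=C1 | intermediate
4 | methyl 3,3-dimethoxypropanoate | COC(=O)CC(OC)OC | starting material
5 | 2-(triphenylphosphoranylidene)propanal | CC(C=O)=P(c1ccccc1)(c1ccccc1)c1ccccc1 | starting material
6 | 3,3-dimethoxypropanal | O=CCC(OC)OC | intermediate
7 | (E)-5,5-dimethoxy-2-methylpent-2-enal | O=C/C(C)=C/CC(OC)OC | intermediate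
8 | 2-(dichloromethyl)-4,4,5,5-tetramethyl-1,3,2-dioxaborolane | ClC(Cl)B1OC(C)(C)C(C)(C)O1 | starting material
9 | 2-[(1E,3E)-6,6-dimethoxy-3-methylhexa-1,3-dien-1-yl]-4,4,5,5-tetramethyl-1,3,2-dioxaborolane | COC(C/C=C(C)/C=C/B1OC(C)(C)C(C)(C)O1)OC | intermediate
10 | potassium [(1E,3E)-6,6-dimethoxy-3-methylhexa-1,3-dien-1-yl]trifluoroborate | COC(C/C=C(C)/C=C/[B-](F)(F)F)OC.[K+] | intermediate
11 | (E)-3-methylpent-2-enoic acid | CC/C(C)=C/C(=O)O | starting material
12 | (1E,3E)-6,6-dimethoxy-3-methylhexa-1,3-dien-1-yl (E)-3-methylpent-2-enoate | CC/C(C)=C/C(=O)O/C=C/C(C)=C/CC(OC)OC | intermediate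
13 | (1S)-1-acetoxy-8-(2,2-dimethoxyethyl)-7-methyl-4-oxo-3,4,4a,5,8,8a-hexahydro-1H-isochromen-5-yl (E)-3-methylpent-2-enoate; cis-fused; H-4a, H-5, H-8, H-8a all cis; 1-OAc cis to H-8a | CC1=C[C@H](OC(=O)/C=C(\C)CC)[C@@H]2C(=O)CO[C@@H](OC(C)=O)[C@@H]2[C@@H]1CC(OC)OC | intermediate
14 | 4-methylidene analogue of 13 (C=O replaced by C=CH2; stereocentres unchanged) | CC1=C[C@H](OC(=O)/C=C(\C)CC)[C@@H]2C(=C)CO[C@@H](OC(C)=O)[C@@H]2[C@@H]1CC(OC)OC | intermediate
15 | bis-epoxide of 14: 6,7-epoxide with oxygen cis to H-5 and H-8; 4-spiro-oxirane with oxygen cis to H-4a and CH2 on the side of C5 | C[C@]12O[C@H]1[C@H](OC(=O)/C=C(\C)CC)[C@@H]3[C@]4(CO4)CO[C@@H](OC(C)=O)[C@@H]3[C@@H]2CC(OC)OC | intermediate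
16 | lactol from 15 (1-OH in place of 1-OAc; anomer mixture) | C[C@]12O[C@H]1[C@H](OC(=O)/C=C(\C)CC)[C@@H]3[C@]4(CO4)COC(O)[C@@H]3[C@@H]2CC(OC)OC | intermediate
17 | 2-(2,2-dimethoxyethyl)-4-[2-(hydroxymethyl)oxiran-2-yl]-1-methyl-3-[(E)-prop-1-enyl]-7-oxabicyclo[4.1.0]heptan-5-yl (E)-3-methylpent-2-enoate; C2, C3, C4, C5 substituents all cis, ring-epoxide oxygen trans to them | C[C@]12O[C@H]1[C@H](OC(=O)/C=C(\C)CC)[C@H]([C@@]3(CO)CO3)[C@H](/C=C/C)[C@@H]2CC(OC)OC | intermediate
18 | carboxylic acid from 17 (CH2OH oxidised to CO2H) | C[C@]12O[C@H]1[C@H](OC(=O)/C=C(\C)CC)[C@H]([C@@]3(C(=O)O)CO3)[C@H](/C=C/C)[C@@H]2CC(OC)OC | intermediate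
19 | methyl ester of 18 (oxirane carbon S, as in the target) | C[C@]12O[C@H]1[C@H](OC(=O)/C=C(\C)CC)[C@H]([C@@]3(C(=O)OC)CO3)[C@H](/C=C/C)[C@@H]2CC(OC)OC | intermediate
20 | methyl (2S)-2-[5-(2,2-dimethoxyethyl)-3-hydroxy-4-methylidene-2-{[(E)-3-methylpent-2-enoyl]oxy}-6-[(E)-prop-1-enyl]cyclohexyl]oxirane-2-carboxylate; C1, C2, C5, C6 substituents all cis, 3-OH trans to the 2-acyloxy group | C=C1[C@@H](O)[C@H](OC(=O)/C=C(\C)CC)[C@H]([C@@]2(C(=O)OC)CO2)[C@H](/C=C/C)[C@@H]1CC(OC)OC | intermediate
21 | (R)-2-methylbutanoic acid | CC[C@@H](C)C(=O)O | starting material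
22 | (2R)-2-methylbutanoate of 20 at the 3-hydroxyl | C=C1[C@@H](OC(=O)[C@H](C)CC)[C@H](OC(=O)/C=C(\C)CC)[C@H]([C@@]2(C(=O)OC)CO2)[C@H](/C=C/C)[C@@H]1CC(OC)OC | intermediate
23 | aldehyde from 22 (CH2CH(OMe)2 becomes CH2CHO) | C=C1[C@@H](OC(=O)[C@H](C)CC)[C@H](OC(=O)/C=C(\C)CC)[C@H]([C@@]2(C(=O)OC)CO2)[C@H](/C=C/C)[C@@H]1CC=O | intermediate
24 | aldoxime of 23 (E/Z mixture) | C=C1[C@@H](OC(=O)[C@H](C)CC)[C@H](OC(=O)/C=C(\C)CC)[C@H]([C@@]2(C(=O)OC)CO2)[C@H](/C=C/C)[C@@H]1CC=NO | intermediate
25 | nitrile oxide from 24 | C=C1[C@@H](OC(=O)[C@H](C)CC)[C@H](OC(=O)/C=C(\C)CC)[C@H]([C@@]2(C(=O)OC)CO2)[C@H](/C=C/C)[C@@H]1CC#[N+][O-] | intermediate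
26 | tricyclic 2-isoxazoline: target skeleton with C2=N–O–CH(CH3) bridging C2 to the side-chain carbon; H-1 trans to H-7a; carbinol carbon S; other centres as in the target | C=C1[C@H]2CC3=NO[C@@H](C)[C@@H]3[C@H]2[C@@H]([C@@]4(C(=O)OC)CO4)[C@@H](OC(=O)/C=C(\C)CC)[C@@H]1OC(=O)[C@H](C)CC | intermediate
27 | C1 epimer of 29 (1-(1-hydroxyethyl) group cis to H-7a) | C=C1[C@H]2CC(=O)[C@H]([C@H](C)O)[C@H]2[C@@H]([C@@]3(C(=O)OC)CO3)[C@@H](OC(=O)/C=C(\C)CC)[C@@H]1OC(=O)[C@H](C)CC | intermediate
28 | C1=C2 trimethylsilyl enol ether of 27 with the side-chain hydroxyl as its trimethylsilyl ether | C=C1[C@H]2CC(O[Si](C)(C)C)=C([C@H](C)O[Si](C)(C)C)[C@H]2[C@@H]([C@@]3(C(=O)OC)CO3)[C@@H](OC(=O)/C=C(\C)CC)[C@@H]1OC(=O)[C@H](C)CC | intermediate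
29 | methyl (2S)-2-[(1R,3aS,5R,6R,7R,7aR)-1-[(1S)-1-hydroxyethyl]-4-methylidene-6-{[(2E)-3-methylpent-2-enoyl]oxy}-5-{[(2R)-2-methylbutanoyl]oxy}-2-oxooctahydro-1H-inden-7-yl]oxirane-2-carboxylate | C=C1[C@H]2CC(=O)[C@@H]([C@H](C)O)[C@H]2[C@@H]([C@@]3(C(=O)OC)CO3)[C@@H](OC(=O)/C=C(\C)CC)[C@@H]1OC(=O)[C@H](C)CC | intermediate
30 | methyl (2S)-2-[(1R,3aS,5R,6R,7R,7aR)-1-[(1S)-1-acetoxyethyl]-4-methylidene-6-{[(2E)-3-methylpent-2-enoyl]oxy}-5-{[(2R)-2-methylbutanoyl]oxy}-2-oxooctahydro-1H-inden-7-yl]oxirane-2-carboxylate (CNP0251769.2) | C=C1[C@H]2CC(=O)[C@@H]([C@H](C)OC(C)=O)[C@H]2[C@@H]([C@@]2(C(=O)OC)CO2)[C@@H](OC(=O)/C=C(\C)CC)[C@@H]1OC(=O)[C@H](C)CC | target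

**Totals and weak points**

Total step count: 18. Longest linear sequence: 16 steps (compound 4 to 30, steps 3–18).

Most likely to fail, first: step 6, where a hindered 1,3,4-trisubstituted dienyl ester may be too sluggish or give regio-/endo-isomers. The fallback uses a more electron-rich diene. It sets out from boronate 9, taken from step 4 before the KHF2 treatment. Oxidation with NaBO3 in THF/H2O gives (E)-6,6-dimethoxy-3-methylhex-3-enal F1. Soft enolisation with TBSOTf/Et3N, possible only at the doubly activated α-CH2, gives the silyl dienol ether tert-butyl{[(1E,3E)-6,6-dimethoxy-3-methylhexa-1,3-dien-1-yl]oxy}dimethylsilane F2. Cycloaddition of F2 with 3 in toluene at 60 °C gives the silyl ether adduct F3. HF·pyridine then frees the C5 alcohol F4, and esterification with acid 11 (DCC, DMAP) comes back to the route at 13.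

Second: step 12, where the aluminium amide may attack the esters or give the ring alkene. The fallback sets out from 19. Opening of the trisubstituted epoxide at its tertiary carbon with PhSeH and catalytic BF3·OEt2 at −78 °C gives the hydroxy selenide F5. Oxidation with H2O2/pyridine triggers selenoxide syn-elimination; the methyl hydrogens are syn to selenium (the ring-fusion hydrogen is anti), so the exocyclic alkene forms, and the route is rejoined at 20.

Third: step 17, where enol-ether regiochemistry and the contra-thermodynamic protonation are both uncertain. The fallback sets out from 27. Dehydration with Burgess reagent gives the (E)-ethylidene ketone F6. Copper-catalysed conjugate borylation (CuCl, NaOtBu, a chiral ferrocenyl bisphosphine, B2pin2, MeOH) places boron on the side-chain carbon under ligand control and protonates C1 from the convex face, giving the β-boryl ketone F7. Oxidation with NaBO3 proceeds with retention and comes back at 29.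

**Further compounds**

F1 | step 6 | (E)-6,6-dimethoxy-3-methylhex-3-enal | O=CC/C(C)=C/CC(OC)OC
F2 | step 6 | tert-butyl{[(1E,3E)-6,6-dimethoxy-3-methylhexa-1,3-dien-1-yl]oxy}dimethylsilane | CC(C)(C)[Si](C)(C)O/C=C/C(C)=C/CC(OC)OC
F3 | step 6 | silyl ether adduct (5-OTBS analogue of 13, same ring stereochemistry) | CC1=C[C@H](O[Si](C)(C)C(C)(C)C)[C@@H]2C(=O)CO[C@@H](OC(C)=O)[C@@H]2[C@@H]1CC(OC)OC
F4 | step 6 | C5 alcohol (5-OH analogue of 13) | CC1=C[C@H](O)[C@@H]2C(=O)CO[C@@H](OC(C)=O)[C@@H]2[C@@H]1CC(OC)OC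
F5 | step 12 | hydroxy selenide (PhSe on the methyl-bearing carbon, trans to the neighbouring OH) | C[C@@]1([Se]c2ccccc2)[C@@H](O)[C@H](OC(=O)/C=C(\C)CC)[C@H]([C@@]3(C(=O)OC)CO3)[C@H](/C=C/C)[C@@H]1CC(OC)OC
F6 | step 17 | (E)-1-ethylidene ketone | C=C1[C@H]2CC(=O)/C(=C/C)[C@H]2[C@@H]([C@@]3(C(=O)OC)CO3)[C@@H](OC(=O)/C=C(\C)CC)[C@@H]1OC(=O)[C@H](C)CC
F7 | step 17 | β-boryl ketone (pinacol boronate in place of the side-chain OH of 29) | C=C1[C@H]2CC(=O)[C@@H]([C@H](C)B3OC(C)(C)C(C)(C)O3)[C@H]2[C@@H]([C@@]4(C(=O)OC)CO4)[C@@H](OC(=O)/C=C(\C)CC)[C@@H]1OC(=O)[C@H](C)CC
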